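The route cuts the 1,2-dioxane ring at C4–C5 and at C6–O, numbering the lactone carbonyl C1 and the chain-bearing peroxy carbon C6. Ring carbon C4 carries a methyl group and the lactone oxygen and sits between the peroxy methine C3 and C5H2. It is therefore traced back to a methyl ketone, with C5=C6 as the alkene of a 2-methyl-1-en-3-yne that places its cation on C6. In one Lewis-acid operation an (R)-3-silylperoxy-4-oxopentanoate (from (S)-malic acid) and the enyne should give the C4–C5 and C6–O bonds, the dioxane ring and the C4 and C6 stereocentres. Alkyne saturation, lactonisation and cinnamyl olefination complete the route.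

Key step: step 9

Remarks on the chemistry:
- Atom labels: C1 lactone carbonyl, C2, C3 (peroxy CH), C4 (carbinol carbon with methyl), C5, C6 (peroxy carbon with methyl and chain), C7–C16 side chain.
- Structure check: the target is 3R,4R,6S. (S)-Malic acid gives (S)-5 and one inversion gives (R)-9. The alkynyl dioxane 14 is 3R,4R,6R; its C6 label becomes S on saturation through CIP priorities only, with no change in geometry. No structural correction was needed.
- Precursor design: triethylsilyl stays on the peroxide because it has to leave from a silyloxonium ion. The triflate is made and used in one flask, the enyne is used in excess, and a hindered pyridine removes adventitious HCl in the annulation.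
- Any 14 that lactonises early converges at step 11.

Step 1
Reactants: 1 (S)-malic acid
Product: 2 (S)-2-(2,2-dimethyl-5-oxo-1,3-dioxolan-4-yl)acetic acid
Conditions: Me2C(OMe)2, TsOH·H2O (cat.), rt
Reagents that add atoms: 2,2-dimethoxypropane, COC(C)(C)OC
Why: Acid-catalysed acetalisation (1,3-dioxolan-4-one formation) takes up only the α-hydroxy acid unit in a five-membered ring, which leaves the future C1 carboxyl free, marks the other carboxyl as the future C4 ketone and does not touch the stereocentre.

Step 2
Reactants: 2 (S)-2-(2,2-dimethyl-5-oxo-1,3-dioxolan-4-yl)acetic acid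
Product: 3 methyl (S)-2-(2,2-dimethyl-5-oxo-1,3-dioxolan-4-yl)acetate
Conditions: MeI, KHCO3, DMF, rt
Reagents that add atoms: iodomethane, CI
Why: Carboxylate O-alkylation (SN2 on iodomethane) with a bicarbonate base is too mild to open or epimerise the dioxolanone.

Step 3
Reactants: 3 methyl (S)-2-(2,2-dimethyl-5-oxo-1,3-dioxolan-4-yl)acetate
Product: 4 methyl (S)-3-hydroxy-4-[methoxy(methyl)amino]-4-oxobutanoate
Conditions: MeNH(OMe)·HCl (1.05 equiv), iPrMgCl (2.1 equiv), THF, −40 → −20 °C
Reagents that add atoms: N,O-dimethylhydroxylamine hydrochloride, CNOC.Cl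
Why: Weinreb aminolysis by the chloromagnesium amide should select the dioxolanone carbonyl, an activated acyl acetal that opens irreversibly with loss of acetone, over the plain methyl ester when one equivalent of amide is used at low temperature; the C3 stereocentre is not involved.

Step 4
Reactants: 4 methyl (S)-3-hydroxy-4-[methoxy(methyl)amino]-4-oxobutanoate
Product: 5 methyl (S)-3-hydroxy-4-oxopentanoate
Conditions: MeMgBr (2.3 equiv), THF, −78 → −20 °C; aq. NH4Cl
Reagents that add atoms: methylmagnesium bromide, C[Mg]Br
Why: Weinreb ketone synthesis: one equivalent of Grignard reagent forms the C3 magnesium alkoxide and the next adds to the amide to give a chelated tetrahedral intermediate that holds until the quench, while the methyl ester reacts far more slowly at −78 °C, so the ketone should form without over-addition or loss of configuration at C3.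

Step 5
Reactants: 6 chlorotriethylsilane
Product: 7 triethylsilyl hydroperoxide
Conditions: H2O2 (anhydrous, ethereal, 5 equiv), pyridine, Et2O, −20 → 0 °C; used as a cold solution
Reagents that add atoms: hydrogen peroxide, OO
Why: Nucleophilic substitution at silicon by hydrogen peroxide, kept in large excess so that the mono-silyl hydroperoxide and not the bis-silyl peroxide forms.

Step 6
Reactants: 5 methyl (S)-3-hydroxy-4-oxopentanoate; 7 triethylsilyl hydroperoxide
Product: 9 methyl (R)-4-oxo-3-[(triethylsilyl)peroxy]pentanoate, via alpha-keto triflate 8 (not isolated)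
Conditions: Tf2O (1.05 equiv), 2,6-di-tert-butyl-4-methylpyridine (DTBMP, 2.2 equiv), CH2Cl2, −78 °C; then 7, −78 → −20 °C
Reagents that add atoms: none
Why: O-Triflation of the α-hydroxy ketone and SN2 O-alkylation of the hydroperoxide by the resulting α-keto triflate (the alkyl triflate route to peroxides) should invert C3 from S to R, the hindered pyridine taking up triflic acid without acting as a nucleophile or as a base toward C2–H and C3–H.

Step 7
Reactants: 10 hept-6-yn-1-ol
Product: 11 tert-butyl(hept-6-yn-1-yloxy)dimethylsilane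
Conditions: TBSCl, imidazole, CH2Cl2, rt
Reagents that add atoms: tert-butyldimethylsilyl chloride, CC(C)(C)[Si](C)(C)Cl
Why: Routine silylation of the primary alcohol (silyl chloride with imidazole) gives an ether that tolerates the Sonogashira coupling and SnCl4 at −78 °C.

Step 8
Reactants: 11 tert-butyl(hept-6-yn-1-yloxy)dimethylsilane; 12 2-bromopropene
Product: 13 tert-butyldimethyl[(8-methylnon-8-en-6-yn-1-yl)oxy]silane
Conditions: Pd(PPh3)2Cl2 (cat.), CuI (cat.), Et3N, 35 °C, sealed vessel
Reagents that add atoms: none
Why: Sonogashira coupling of the terminal alkyne with the vinyl bromide builds the conjugated enyne with its 1,1-disubstituted alkene in one step.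

Step 9
Reactants: 9 methyl (R)-4-oxo-3-[(triethylsilyl)peroxy]pentanoate; 13 tert-butyldimethyl[(8-methylnon-8-en-6-yn-1-yl)oxy]silane
Product: 14 methyl 2-[(3R,4R,6R)-6-[7-(tert-butyldimethylsilyloxy)hept-1-yn-1-yl]-4-hydroxy-4,6-dimethyl-1,2-dioxan-3-yl]acetate
Conditions: SnCl4 (1.2 equiv), DTBMP (0.2 equiv), CH2Cl2, −78 °C; then 13 (2 equiv), −78 °C; aq. NaHCO3
Reagents that add atoms: none
Why: Proposed new method: SnCl4 should bind the C4 ketone oxygen and the C3-bound peroxide oxygen of 9 in a five-membered chelate, the CH2 terminus of enyne 13 then adds to C4 (Prins-type carbonyl addition), and the tertiary propargylic cation at C6 is trapped by the silylated peroxide oxygen, which gives up its silyl group as Et3SiCl. The closest known reaction types are the Lewis-acid [3+2] annulation of silylperoxy-derived peroxycarbenium ions with alkenes to 1,2-dioxolanes and chelation-controlled Prins, ene and Hosomi–Sakurai additions to α-alkoxy ketones. The 1,2-dioxane closes 6-exo, oxygen onto the cationic C6 with the alkynyl (allenyl) unit staying outside the ring, through a chair. C4 is set by 1,2-induction from C3: attack on the chelate anti to the CH2CO2Me arm places the C4 oxygen cis to that arm (3R,4R). C6 is set by 1,3-induction in the chair: the tin-bound C4 oxygen must be axial to stay chelated, so the rod-like alkynyl group takes the 1,3-diaxial site and both methyl groups sit equatorial (6R). The step needs carbonyl addition to win over acid-induced O–O heterolysis, and Markovnikov addition of the alkene; low temperature, an aprotic chelating Lewis acid with a proton scavenger, the 1,1-disubstituted alkene and an excess of enyne are meant to secure both.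

Step 10
Reactants: 14 methyl 2-[(3R,4R,6R)-6-[7-(tert-butyldimethylsilyloxy)hept-1-yn-1-yl]-4-hydroxy-4,6-dimethyl-1,2-dioxan-3-yl]acetate
Product: 16 methyl 2-[(3R,4R,6S)-6-[7-(tert-butyldimethylsilyloxy)heptyl]-4-hydroxy-4,6-dimethyl-1,2-dioxan-3-yl]acetate, via cis-alkene 15 (not isolated)
Conditions: KO2CN=NCO2K (large excess, in portions), AcOH, MeOH–CH2Cl2, 0 °C → rt
Reagents that add atoms: none
Why: Diimide, released from the azodicarboxylate salt by acetic acid, transfers hydrogen through a concerted six-centre transition state to the alkyne and then to the cis-alkene without reducing the O–O bond or the ester; no stereocentre is touched.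

Step 11
Reactants: 16 methyl 2-[(3R,4R,6S)-6-[7-(tert-butyldimethylsilyloxy)heptyl]-4-hydroxy-4,6-dimethyl-1,2-dioxan-3-yl]acetate
Product: 18 (3S,4aR,7aR)-3-(7-hydroxyheptyl)-3,4a-dimethyltetrahydrofuro[3,2-c][1,2]dioxin-6(3H)-one, via desilylated hydroxy ester 17 (not isolated)
Conditions: CSA (cat.), MeOH, rt; then evaporate, CSA (cat.), CH2Cl2, rt
Reagents that add atoms: none
Why: Acid-catalysed methanolysis of the primary silyl ether is followed by acid-catalysed lactonisation (intramolecular transesterification) of the C4 hydroxyl, which is cis to the C3 acetate arm, onto the methyl ester once methanol is removed; the saturated tertiary dialkyl peroxide should tolerate catalytic sulfonic acid.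

Step 12
Reactants: 18 (3S,4aR,7aR)-3-(7-hydroxyheptyl)-3,4a-dimethyltetrahydrofuro[3,2-c][1,2]dioxin-6(3H)-one
Product: 19 7-[(3S,4aR,7aR)-3,4a-dimethyl-6-oxohexahydrofuro[3,2-c][1,2]dioxin-3-yl]heptanal
Conditions: Dess–Martin periodinane, CH2Cl2, rt
Reagents that add atoms: none
Why: Dess–Martin oxidation stops at the aldehyde under mildly acidic conditions that dialkyl peroxides and the lactone tolerate.

Step 13
Reactants: 19 7-[(3S,4aR,7aR)-3,4a-dimethyl-6-oxohexahydrofuro[3,2-c][1,2]dioxin-3-yl]heptanal; 20 diethyl [(E)-3-phenylprop-2-en-1-yl]phosphonate (diethyl cinnamylphosphonate)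
Product: 21 plakortolide Q, (3S,4aR,7aR)-3,4a-dimethyl-3-[(7E,9E)-10-phenyldeca-7,9-dien-1-yl]tetrahydrofuro[3,2-c][1,2]dioxin-6(3H)-one
Conditions: 20 (1.5 equiv), NaHMDS (1.4 equiv), THF, −78 °C; then 19, −78 → 0 °C
Reagents that add atoms: none
Why: Horner–Wadsworth–Emmons olefination with the preformed allylic phosphonate anion (phosphonate in slight excess over base) should form C13=C14 with E selectivity, the C15=C16 geometry coming from the reagent, because carbonyl addition at −78 °C is faster than deprotonation of the lactone.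

Compound list
1 | (S)-malic acid | O[C@@H](CC(=O)O)C(=O)O | starting material
2 | (S)-2-(2,2-dimethyl-5-oxo-1,3-dioxolan-4-yl)acetic acid | CC1(C)O[C@@H](CC(=O)O)C(=O)O1 | intermediate
3 | methyl (S)-2-(2,2-dimethyl-5-oxo-1,3-dioxolan-4-yl)acetate | CC1(C)O[C@@H](CC(=O)OC)C(=O)O1 | intermediate
4 | methyl (S)-3-hydroxy-4-[methoxy(methyl)amino]-4-oxobutanoate | O[C@@H](CC(=O)OC)C(=O)N(C)OC | intermediate
5 | methyl (S)-3-hydroxy-4-oxopentanoate | CC(=O)[C@@H](O)CC(=O)OC | intermediate
6 | chlorotriethylsilane | CC[Si](Cl)(CC)CC | starting material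
7 | triethylsilyl hydroperoxide | CC[Si](CC)(CC)OO | intermediate
8 | methyl (S)-4-oxo-3-(trifluoromethylsulfonyloxy)pentanoate (not isolated) | CC(=O)[C@@H](OS(=O)(=O)C(F)(F)F)CC(=O)OC | intermediate
9 | methyl (R)-4-oxo-3-[(triethylsilyl)peroxy]pentanoate | CC(=O)[C@@H](CC(=O)OC)OO[Si](CC)(CC)CC | intermediate
10 | hept-6-yn-1-ol | C#CCCCCCO | starting material
11 | tert-butyl(hept-6-yn-1-yloxy)dimethylsilane | C#CCCCCCO[Si](C)(C)C(C)(C)C | intermediate
12 | 2-bromopropene | CC(Br)=C | starting material
13 | tert-butyldimethyl[(8-methylnon-8-en-6-yn-1-yl)oxy]silane | C=C(C)C#CCCCCCO[Si](C)(C)C(C)(C)C | intermediate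
14 | methyl 2-[(3R,4R,6R)-6-[7-(tert-butyldimethylsilyloxy)hept-1-yn-1-yl]-4-hydroxy-4,6-dimethyl-1,2-dioxan-3-yl]acetate | C[C@]1(C#CCCCCCO[Si](C)(C)C(C)(C)C)C[C@@](C)(O)[C@@H](CC(=O)OC)OO1 | intermediate
15 | methyl 2-[(3R,4R,6R)-6-[(Z)-7-(tert-butyldimethylsilyloxy)hept-1-en-1-yl]-4-hydroxy-4,6-dimethyl-1,2-dioxan-3-yl]acetate (not isolated) | C[C@]1(/C=C\CCCCCO[Si](C)(C)C(C)(C)C)C[C@@](C)(O)[C@@H](CC(=O)OC)OO1 | intermediate
16 | methyl 2-[(3R,4R,6S)-6-[7-(tert-butyldimethylsilyloxy)heptyl]-4-hydroxy-4,6-dimethyl-1,2-dioxan-3-yl]acetate | C[C@]1(CCCCCCCO[Si](C)(C)C(C)(C)C)C[C@@](C)(O)[C@@H](CC(=O)OC)OO1 | intermediate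
17 | methyl 2-[(3R,4R,6S)-4-hydroxy-6-(7-hydroxyheptyl)-4,6-dimethyl-1,2-dioxan-3-yl]acetate (not isolated) | C[C@]1(CCCCCCCO)C[C@@](C)(O)[C@@H](CC(=O)OC)OO1 | intermediate
18 | (3S,4aR,7aR)-3-(7-hydroxyheptyl)-3,4a-dimethyltetrahydrofuro[3,2-c][1,2]dioxin-6(3H)-one | C[C@]1(CCCCCCCO)C[C@@]2(C)OC(=O)C[C@H]2OO1 | intermediate
19 | 7-[(3S,4aR,7aR)-3,4a-dimethyl-6-oxohexahydrofuro[3,2-c][1,2]dioxin-3-yl]heptanal | C[C@]1(CCCCCCC=O)C[C@@]2(C)OC(=O)C[C@H]2OO1 | intermediate
20 | diethyl [(E)-3-phenylprop-2-en-1-yl]phosphonate | CCOP(=O)(OCC)C/C=C/c1ccccc1 | starting material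
21 | plakortolide Q, (3S,4aR,7aR)-3,4a-dimethyl-3-[(7E,9E)-10-phenyldeca-7,9-dien-1-yl]tetrahydrofuro[3,2-c][1,2]dioxin-6(3H)-one | C[C@]1(CCCCCC/C=C/C=C/c2ccccc2)C[C@@]2(C)OC(=O)C[C@H]2OO1 | target

Total step count: 13. Longest linear sequence: 10 steps (1, 2, 3, 4, 6, 9, 10, 11, 12, 13).

Steps most likely to fail

Step 9 (proposed new method). Process at risk: the enyne is a weak π-nucleophile, so other pathways may outrun the peroxide ring closure. These are Lewis-acid-induced O–O heterolysis with acyl migration in the α-peroxy ketone, proton loss from the propargylic cation (ene product) and chloride capture. Facial selectivity may also erode if the ester rather than the peroxide oxygen holds the tin. Fallback (known reaction types only; sets out from 9, returns at 16 and so also by-passes step 10): the two bonds are made in separate operations. The Grignard reagent [6-(tert-butyldimethylsilyloxy)hexyl]magnesium bromide F1 is made from commercial (6-bromohexyloxy)(tert-butyl)dimethylsilane and magnesium. It is coupled under Li2CuCl4 catalysis with commercial [2-(chloromethyl)allyl]trimethylsilane to give the allylsilane tert-butyldimethyl({8-[(trimethylsilyl)methyl]non-8-en-1-yl}oxy)silane F2. Chelation-controlled Hosomi–Sakurai addition of F2, a far stronger nucleophile than 13, to the SnCl4 complex of 9 at −78 °C should give the homoallylic alcohol methyl (3R,4R)-13-(tert-butyldimethylsilyloxy)-4-hydroxy-4-methyl-6-methylidene-3-[(triethylsilyl)peroxy]tridecanoate F3, with the same C3/C4 relationship as 14. Buffered fluoride (TBAF/AcOH, THF, −20 °C) should remove the peroxide silyl group much faster than the primary silyl ether, giving the hydroperoxide methyl (3R,4R)-13-(tert-butyldimethylsilyloxy)-3-hydroperoxy-4-hydroxy-4-methyl-6-methylidenetridecanoate F4. Hg(OAc)2 in CH2Cl2 then closes the 1,2-dioxane by Markovnikov 6-exo cycloperoxymercuration to the organomercurial methyl 2-[(3R,4R,6S)-6-[(acetoxymercurio)methyl]-6-[7-(tert-butyldimethylsilyloxy)heptyl]-4-hydroxy-4-methyl-1,2-dioxan-3-yl]acetate F5. Alkaline NaBH4 demercuration turns CH2Hg into the C6 methyl group and gives 16. This closure offers little control at C6, so the C6 epimer would have to be removed by chromatography.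

Step 6. Process at risk: the silyl hydroperoxide may dismutate or act as a silyl donor instead of as an oxygen nucleophile. Triflate 8 may also lose triflic acid toward the conjugated enone or enolise at C3 (racemisation) before substitution. Fallback (sets out from 5, returns at 9): the O–O unit is brought in as a robust masked hydroperoxide and silylated afterwards. Triflate 8, generated as in step 6, is treated with 2-methoxypropan-2-yl hydroperoxide F6 (obtained by ozonolysis of 2,3-dimethylbut-2-ene in methanol) and DTBMP. This should give, with inversion, the peroxyketal methyl (R)-3-[(2-methoxypropan-2-yl)peroxy]-4-oxopentanoate F7. Aqueous acetic acid unmasks the α-hydroperoxy ketone methyl (R)-3-hydroperoxy-4-oxopentanoate F8, and Et3SiOTf/DTBMP at −78 °C silylates the hydroperoxide oxygen to give 9.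

Step 13. Process at risk: the phosphonate carbanion is basic enough to deprotonate C2 of the lactone, which would expel the C3 peroxide oxygen (β-elimination with opening of the dioxane). The new C13=C14 bond may also form with incomplete E selectivity. Fallback (sets out from 19, returns at 21): a Wittig reaction with the much less basic semi-stabilised ylide from commercial cinnamyltriphenylphosphonium bromide (NaHMDS, THF, −78 °C → rt). It is expected to give 21 together with its 13Z isomer, (3S,4aR,7aR)-3,4a-dimethyl-3-[(7Z,9E)-10-phenyldeca-7,9-dien-1-yl]tetrahydrofuro[3,2-c][1,2]dioxin-6(3H)-one F9. Catalytic iodine in CH2Cl2 under visible light should then equilibrate the 1-aryl diene to the E,E isomer 21 without touching the peroxide.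

Further compounds
F1 | step 9 | [6-(tert-butyldimethylsilyloxy)hexyl]magnesium bromide | CC(C)(C)[Si](C)(C)OCCCCCC[Mg]Br
F2 | step 9 | tert-butyldimethyl({8-[(trimethylsilyl)methyl]non-8-en-1-yl}oxy)silane | C=C(C[Si](C)(C)C)CCCCCCCO[Si](C)(C)C(C)(C)C
F3 | step 9 | methyl (3R,4R)-13-(tert-butyldimethylsilyloxy)-4-hydroxy-4-methyl-6-methylidene-3-[(triethylsilyl)peroxy]tridecanoate | C=C(CCCCCCCO[Si](C)(C)C(C)(C)C)C[C@@](C)(O)[C@@H](CC(=O)OC)OO[Si](CC)(CC)CC
F4 | step 9 | methyl (3R,4R)-13-(tert-butyldimethylsilyloxy)-3-hydroperoxy-4-hydroxy-4-methyl-6-methylidenetridecanoate | C=C(CCCCCCCO[Si](C)(C)C(C)(C)C)C[C@@](C)(O)[C@@H](CC(=O)OC)OO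
F5 | step 9 | methyl 2-[(3R,4R,6S)-6-[(acetoxymercurio)methyl]-6-[7-(tert-butyldimethylsilyloxy)heptyl]-4-hydroxy-4-methyl-1,2-dioxan-3-yl]acetate | CC(=O)O[Hg]C[C@]1(CCCCCCCO[Si](C)(C)C(C)(C)C)C[C@@](C)(O)[C@@H](CC(=O)OC)OO1
F6 | step 6 | 2-methoxypropan-2-yl hydroperoxide | COC(C)(C)OO
F7 | step 6 | methyl (R)-3-[(2-methoxypropan-2-yl)peroxy]-4-oxopentanoate | CC(=O)[C@@H](CC(=O)OC)OOC(C)(C)OC
F8 | step 6 | methyl (R)-3-hydroperoxy-4-oxopentanoate | CC(=O)[C@@H](CC(=O)OC)OO
F9 | step 13 | (3S,4aR,7aR)-3,4a-dimethyl-3-[(7Z,9E)-10-phenyldeca-7,9-dien-1-yl]tetrahydrofuro[3,2-c][1,2]dioxin-6(3H)-one | C[C@]1(CCCCCC/C=C\C=C\c2ccccc2)C[C@@]2(C)OC(=O)C[C@H]2OO1
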